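Late in a run, monomer in chains stands beside the free monomer that is left, and each meeting of the two makes side product.

    free monomer + monomer in chains → side product (k1 = 5.7 × 10⁻⁴ M⁻¹ s⁻¹)
    2 growing radical → dead chain (k2 = 7 × 10⁷ M⁻¹ s⁻¹)
    free monomer + growing radical → monomer in chains + growing radical, rate k3*[growing radical]*[free monomer] (k3 = 30000 M⁻¹ s⁻¹)
    free monomer + initiating radical → growing radical + monomer in chains (k4 = 6.1 × 10⁵ M⁻¹ s⁻¹)
    monomer in chains → over-reaction product (k5 = 2.7 × 10⁻⁷ s⁻¹)
    2 free monomer → self-condensation product (k6 = 8.7 × 10⁻⁴ M⁻¹ s⁻¹)
    initiator → 2 initiating radical (k7 = 1.4 × 10⁻⁵ s⁻¹)

common to all: initiator 0.5 mol%

|  | free monomer | time | remark |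
|---|---|---|---|
| maple | 0.54 M (fed, over 3.00 h) | 3.0 h | all but free monomer at the start; free monomer goes in evenly over 3.00 h, the run ends at 3.0 h |
| alder | 0.54 M | 3.0 h | everything together in a closed stirred flask, run for 3.0 h |
| cedar | 0.54 M |  | one stirred flow tank at steady state, fed with the mixture as stated, mean residence time 9.00 h |
| oak | 0.54 M |  | one stirred flow tank at steady state, fed with the mixture as stated, mean residence time 3.0 h |

- percentages count the free monomer that a species holds: one side product or self-condensation product counts as two
- two of one species on the left: rate k times its square, two consumed each time
- the stated concentrations are those of everything mixed, before any reaction; amounts are the same in each set-up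
- the feed brings no volume worth counting
- the share counts what is present at the end, not what went on to other products
- run time (maple): 3.0 h

* order of the set-ups by the share of monomer in chains in all that became monomer in chains or side product, at the outlet or at the end, highest first (maple / alder / cedar / oak)
* share of monomer in chains in all that became monomer in chains or side product, at the outlet or at the end, maple
* share of monomer in chains in all that became monomer in chains or side product, at the outlet or at the end, alder
* share of monomer in chains in all that became monomer in chains or side product, at the outlet or at the end, cedar
* share of monomer in chains in all that became monomer in chains or side product, at the outlet or at the end, oak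

Oak and cedar are the same flow tank on the same feed, and they part in residence time, 3.0 h against 9.00 h. At steady state side product leaves as fast as it forms, so its amount is the side reaction's constant times free monomer times monomer in chains times residence time. Each side product counts as two, and monomer in chains drops out of the ratio, which gives the share, a selectivity:

share = 1 / (1 + wear rate × f × residence time)

Here f is the fraction of the free monomer charge left at the outlet. The value 2.22 h⁻¹ is the wear rate, twice the side reaction's constant times the charge of free monomer.

To find f, start from the radicals, which come from the initiator, charged at 0.00270 M, less than the free monomer. The tank holds that charge divided by one plus decay constant times residence time. If growing radicals die as fast as they form, oak holds 2.17 × 10⁻⁸ M of them. At that level a growing radical in oak lasts about 0.330 s, far shorter than the residence time, so the assumption stands. Cedar holds less, 1.93 × 10⁻⁸ M. The free monomer balance is: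

f = 1 / (1 + growth + self-condensation + side reaction)

Growth, the propagation constant times radical level times residence time, is 7.02 in oak and 18.7 in cedar. A first f from growth, put into the other two terms, gives 8.82% for oak and 3.63% for cedar. The step to over-reaction product is dropped, its half-life being longer than either residence time.

Cedar's f falls by less than its time grows, so cedar wears harder: the reckoning gives oak 63.0% and cedar 58.0%. It stops at the tanks.

The forecast says alder > maple > oak > cedar, with 75.5%, 78.5%, 56.6% and 61.6% in the order asked, the loss being “worse the longer the residence time”. Both its tank values lie below this reckoning.

The simulation gives alder > maple > oak > cedar, with maple 74.5%, alder 78.7%, cedar 56.7% and oak 61.6%, so the forecast holds within its margins. Its order of the tanks stands as long as free monomer times residence time is smaller in oak than in cedar, as the outlet readings show. Free monomer reads 9.39% at oak's outlet, and the wear rate turns that into a share of 61.5%. Cedar's outlet reads 3.83%, which gives a share of 56.6%.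

All constants come from no measurement; the run is a simulation.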